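The readings were generated by integration with constants of no real substance; noise was put on by code.

The partner is what separates the south-west flask from its neighbour, the west run: the charges of starting material, protic impurity and free catalyst match, and the partner charge differs.

| flask | starting material | partner | protic impurity | free catalyst | remark |
|---|---|---|---|---|---|
| south-west | 20 mM | 21 mM | 20 mM | 0.24 mM | the very flask that is asked about, followed so far |
| west | 20 mM | 14 mM | 20 mM | 0.24 mM | run made earlier |
| flask | 20 mM | 21.0 mM | 20.0 mM | 0.24 mM |  |

| run | time / h | product / % |
|---|---|---|
| south-west | 0.833 | 20.8 |
| south-west | 1.50 | 34.2 |
| south-west | 2.50 | 48.2 |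
| south-west | 3.00 | 53.2 |
| south-west | 4.00 | 57.7 |
| west | 0.833 | 18.6 |
| west | 2.50 | 37.3 |
| west | 5.00 | 43.1 |
| west | 8.00 | 43.4 |
| west | 10.0 | 43.0 |

(standard deviation of a reading: 0.5 percentage points)

- steps under discussion: starting material + free catalyst -> catalyst intermediate A; catalyst intermediate A -> catalyst intermediate B; partner + catalyst intermediate B -> catalyst intermediate C; catalyst intermediate C -> released group + catalyst intermediate D; catalyst intermediate D -> free catalyst + product; partner + protic impurity -> quenched reagent
- no earlier run changes the charge of free catalyst; that part of a forecast is a guess

- factor on the rate of making product when 30 % of the starting material are converted if free catalyst is charged twice over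
- factor on the rate when 30 % of the starting material are converted if free catalyst is charged at 0.050 mM instead

In the west run you see product stop near 8.63 mM while 56.8 % of the starting material has not become product. I read that stop as the partner's doing, so the partner is the limiting reagent. Its charge of 14 mM exceeds that product by 5.37 mM, and I book this difference to the quench by protic impurity. Take as the carried quantity the share of the partner charge that never reaches product, the toll: 38.3 %.

The south-west flask holds 21.0 mM of partner against the same impurity. With the same toll I reckon its product to end at 12.9 mM, or 64.8 % of the starting material, higher than the west run. Its last reading, 57.7 % at 4.00 h, lies below that.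

For the two factors, work in powers of ten, on the guess that the rate follows the catalyst. Doubling adds 0.301 to the logarithm of the rate. The smaller charge is a factor 0.208, which adds −0.682. On that guess a smaller charge gives the quench longer per unit of product and a doubled charge gives it less time, so at the same conversion I expect a larger toll and less partner with the smaller charge, and the reverse with the doubled one. My reckoning is therefore a doubling factor a little above 2 and a ratio below 0.208.

The forecast gives 2.15 (1.9 to 2.4) for doubling and 0.07 (0.02 to 0.13) for the smaller charge, where, in its words, “the quench wins”.

The flask gives 2.21 for doubling and 0.0527 for the smaller charge, the latter below 0.208, and its toll at 10.0 h is 40.9 % against 38.3 % read for the west run.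

starting material + free catalyst → catalyst intermediate A (k = 62.9 M⁻¹ min⁻¹); catalyst intermediate A → catalyst intermediate B (k = 4.02 min⁻¹); partner + catalyst intermediate B → catalyst intermediate C (k = 67.9 M⁻¹ min⁻¹); catalyst intermediate C → released group + catalyst intermediate D (k = 132 min⁻¹); catalyst intermediate D → free catalyst + product (k = 1.40 min⁻¹); partner + protic impurity → quenched reagent (k = 0.322 M⁻¹ min⁻¹) At 1.00 h the cycle and the quench were running side by side in this flask, with product at 24.7 %, quenched reagent at 5.15 mM and catalyst intermediate B holding 39.8 % of the catalyst. By 5.00 h in this flask partner was down to 1.34 % of its charge, catalyst intermediate B, now the resting state, held 94.3 %, and product stood at 60.9 %, reaching 62.1 % at 10.0 h.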